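The readings are calculated from invented constants, and the scatter is random.

At early times the left-handed product follows the catalyst: at 10.0 s it stands at 2.3 % in the autumn run and 7.6 % in the midnight run, a ratio of 3.30 for a loading ratio of 2.95. Yet at 120 s the same two runs differ by a ratio of 2.04.

common to all: left-handed substrate 0.78 M; right-handed substrate 0.78 M
- autumn: coupling partner 3 equiv; free catalyst 0.21 mol%; run made earlier
- midnight: coupling partner 3 equiv; free catalyst 0.62 mol%; run made earlier
- Sunday's: coupling partner 3.00 equiv; free catalyst 1 mol%; time 2.0 min
- Friday's: coupling partner 3.00 equiv; free catalyst 0.3 mol%; time 2.0 min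

- autumn (time / s: left-handed product / %, right-handed product / %): 10.0: 2.3, 0; 20.0: 4.7, 0; 30.0: 6.0, 0.4; 60.0: 9.7, 2.1; 120: 14.0, 3.3
- midnight (time / s: left-handed product / %, right-handed product / %): 10.0: 7.6, 0.1; 30.0: 16.2, 1.3; 60.0: 23.7, 2.8; 80.0: 26.2, 4.0; 120: 28.5, 6.1

(scatter of a reading: 0.5 percentage points)

- free catalyst is single-handed; left-handed substrate and right-handed substrate are mirror images of each other, charged as a racemate, each of them at the stated concentration
- the numbers in the tables scatter with a standard deviation of 0.5 percentage points
- an excess is the difference of the two amounts in percent of their sum
- an excess is below zero if the other one leads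

- which of the two ends with the higher excess of left-handed product over right-handed product in the product ("neither" if they lie within 2 percentage points) (Sunday's / Friday's / neither)
- excess of left-handed product over right-handed product in the product at the end, Sunday's
- excess of left-handed product over right-handed product in the product at the end, Friday's

We narrow this gap by counting what is left, not what is made. The left-handed substrate is a fraction 0.5 of the two substrates charged together, and the left-handed product draws on it. We define the exposure as the number of time constants of a first-order (pseudo-first-order) decay that the substrate has lived through: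

exposure = ln( c(left-handed substrate) charged / c(left-handed substrate) charged but not yet read as left-handed product )

At 120 s the autumn run has 0.329 and the midnight run 0.844, a ratio of 2.57, which is nearer the loading ratio than the ratio of the amounts made. So we scale exposure with loading, from the nearer run, for the same time:

Sunday's: exposure 1.36, fraction left 0.256, left-handed product 37.2 %

Friday's: exposure 0.469, fraction left 0.625, left-handed product 18.8 %

Between 80.0 s and 120 s, on the way to its exposure of 0.844, the midnight run added 2.3 percentage points of left-handed product and 2.1 points of right-handed product. So we expect Sunday's, whose exposure is higher than Friday's, to end with the lower excess, though we put no figure on it.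

The forecast says Friday's, with 60 % for Sunday's and 64 % for Friday's, since the “left-handed substrate is largely used up”. Its left-handed product for Sunday's is about 36%, against our 37.2 %.

The flask gives Friday's: 60.1 % for Sunday's and 66.7 % for Friday's.

    free catalyst + left-handed substrate ⇌ catalyst intermediate A (K = 1.90 M⁻¹, k = 15.0 M⁻¹ s⁻¹)
    free catalyst + right-handed substrate ⇌ catalyst intermediate B (K = 1.80 M⁻¹, k = 29.0 M⁻¹ s⁻¹)
    coupling partner + catalyst intermediate A → free catalyst + left-handed product (k = 5.80 M⁻¹ s⁻¹)
    coupling partner + catalyst intermediate B → free catalyst + right-handed product (k = 0.0970 M⁻¹ s⁻¹)
    left-handed product ⇌ right-handed product (k = 0.00230 s⁻¹)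
    coupling partner + free catalyst → spent catalyst (k = 6.50 × 10⁻⁴ M⁻¹ s⁻¹)
    2 coupling partner → homo dimer (k = 0.00500 M⁻¹ s⁻¹)

In Sunday's, from 1.00 min to 2.00 min, the left-handed product went from 31.7 % to 36.1 % and the right-handed product from 4.34 % to 8.99 %. Read back from the left-handed product, the exposure is 0.465 for Friday's against our 0.469, and 1.28 for Sunday's against the 1.36 we scaled from the midnight run's 0.844.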